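**Retrosynthetic overview**
1. The strategy rests on ring A and its junction: the quaternary C5 (C19) cis-fused to C10–H, the C4=C18 methylene beside it and the vicinal C2/C3 oxygens are together the footprint of a 1-methoxyallenyl group moved from C2 to C5 by a [3,3] shift.
2. Backwards: C15 acid ⇐ allylic alcohol; diosphenol ⇐ Rubottom-type oxidation of the C2=C3 silyloxy/methoxy alkene; C7–OAc ⇐ C6=C7 enol ether; C4–C5 ⇐ anionic oxy-Cope rearrangement of a 2-(1-methoxyallenyl)bicyclo[2.2.2]oct-5-en-2-ol.
3. The bicycle ⇐ methoxyallenyllithium + ketone ⇐ masked o-benzoquinone intramolecular Diels–Alder of 2,6-dimethoxy-4-methylphenol with a (Z)-allylic alcohol, then SmI2 deketalization and C20 deoxygenation through a chiral sulfonate that also resolves the racemate.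
4. The allylic alcohol ⇐ Eschenmoser–Claisen rearrangement (E-C13=C14) and Z-selective Wittig olefination of an α-alkoxy ketone (Z-C8=C9).
5. Ring order: arene → bicyclo[2.2.2]octene (the carbons of ring B plus the C1–C2 bridge) → ring A closed and ring B released in the key step.

Key step: step 11

Remark: clerodane numbers are used throughout (in the bicycle C7 and C10 are bridgeheads, the bridges are C1–C2, C8–C9 and C5=C6); an enantioselective ketalization of the phenol by an external alcohol is not established chemistry, so the cycloadduct is made racemic and resolved in step 8 by a chiral sulfonate that then serves as the leaving group.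

**Route**

Step 1
Reactants: 1 (tert-butyldimethylsilyloxy)acetaldehyde; 2 isopropenylmagnesium bromide
Product: 3 rac-1-[(tert-butyldimethylsilyl)oxy]-3-methylbut-3-en-2-ol
Conditions: THF, −78 → 0 °C; aq. NH4Cl
Reagents that add atoms: none
Why: Grignard 1,2-addition to an aldehyde; the carbinol centre is racemic and is erased in step 2.

Step 2
Reactants: 3 rac-allylic alcohol; 4 N,N-dimethylacetamide dimethyl acetal
Product: 6 (4E)-6-[(tert-butyldimethylsilyl)oxy]-N,N,4-trimethylhex-4-enamide, via ketene N,O-acetal 5 (not isolated)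
Conditions: xylene, 140 °C, MeOH distilled off
Reagents that add atoms: none
Why: Eschenmoser–Claisen rearrangement; the chair transition state with the CH2OTBS group equatorial should give the (E)-trisubstituted C13=C14 alkene and forms the C11–C12 bond.

Step 3
Reactants: 6 (4E)-amide; 7 tributyl[(methoxymethoxy)methyl]stannane
Product: 9 (5E)-7-[(tert-butyldimethylsilyl)oxy]-1-(methoxymethoxy)-5-methylhept-5-en-2-one, via (methoxymethoxy)methyllithium 8 (not isolated)
Conditions: 7, n-BuLi, THF, −78 °C; then 6, −78 → −20 °C; aq. NH4Cl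
Reagents that add atoms: none
Why: tin–lithium exchange gives the α-alkoxymethyllithium, and its addition to the tertiary amide stops at the tetrahedral adduct, which gives the ketone on work-up (acylation of an organolithium by an N,N-dimethylamide).

Step 4
Reactants: 9 α-(methoxymethoxy) ketone; 10 ethyltriphenylphosphonium bromide
Product: 12 tert-butyl({(2E,6Z)-6-[(methoxymethoxy)methyl]-3-methylocta-2,6-dien-1-yl}oxy)dimethylsilane, via ethylidenetriphenylphosphorane 11 (not isolated)
Conditions: 10, KHMDS, THF, 0 °C; then 9, −78 °C → rt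
Reagents that add atoms: none
Why: Wittig olefination of an α-alkoxy ketone with a non-stabilized ylide, a combination known to place the new alkyl group cis to the alkoxymethyl group, so the (Z)-C8=C9 alkene (C17 cis to C20) should predominate.

Step 5
Reactants: 12 (2E,6Z)-MOM ether
Product: 13 (2Z)-2-{(3E)-5-[(tert-butyldimethylsilyl)oxy]-3-methylpent-3-en-1-yl}but-2-en-1-ol
Conditions: MgBr2·OEt2, n-BuSH, Et2O, rt
Reagents that add atoms: none
Why: Lewis acid–thiol cleavage of the MOM acetal, under which the primary TBS ether and both trisubstituted alkenes are expected to survive.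

Step 6
Reactants: 13 (Z)-allylic alcohol (2 equiv, excess recovered); 14 2,6-dimethoxy-4-methylphenol
Product: 16 racemic tricyclic Diels–Alder adduct (ketal-bridged bicyclo[2.2.2]octenone), via masked o-benzoquinone 15 (not isolated)
Conditions: PhI(OAc)2, CH2Cl2, 0 °C → rt; then toluene, 110 °C
Reagents that add atoms: none
Why: oxidative dearomatization to the mixed o-quinone monoketal and intramolecular Diels–Alder reaction; the three-atom tether forces C9 onto the diene terminus next to the ketal with C20 on the side of the ketal bridge, and suprafacial addition to the (Z)-alkene puts the C8 methyl cis to C20, so C7, C8, C9 and C10 are set in their relative configuration (racemate).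

Step 7
Reactants: 16 racemic tricyclic adduct
Product: 17 racemic C20-hydroxy ketone
Conditions: SmI2 (5 equiv), THF/MeOH, −78 °C → rt
Reagents that add atoms: none
Why: samarium diiodide reductive cleavage of both C–O bonds at C1 α to the ketone (deketalization), which frees the C20 hydroxyl; the bridgehead C7 methoxy should stay because its C–O bond cannot align with the ketyl π system (no bridgehead enolate).

Step 8
Reactants: 17 racemic C20-hydroxy ketone
Product: 18 (1S)-camphor-10-sulfonate of the target-series enantiomer
Conditions: (1S)-(+)-10-camphorsulfonyl chloride, Et3N, DMAP (cat.), CH2Cl2, 0 °C; the two diastereomers separated by chromatography or crystallization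
Reagents that add atoms: (1S)-(+)-10-camphorsulfonyl chloride, CC1(C)[C@@H]2CC[C@@]1(CS(=O)(=O)Cl)C(=O)C2
Why: sulfonylation of the primary alcohol with an enantiopure sulfonyl chloride turns the racemate into two separable diastereomers (classical resolution) and activates C20 at the same time; the configuration of the diastereomer kept is to be assigned by X-ray analysis against the camphor unit.

Step 9
Reactants: 18 camphorsulfonate
Product: 21 enantiopure C20-methyl ketone, via neopentyl iodide 19 (not isolated), via alkylzinc iodide 20 (not isolated)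
Conditions: NaI, Zn dust, HMPA (or DMPU), 105 °C; aq. NH4Cl
Reagents that add atoms: none
Why: Finkelstein displacement of the sulfonate followed by zinc reduction of the iodide (reductive removal of a sulfonyloxy group), which tolerates the ketone and the silyl ether and leaves C20 as methyl.

Step 10
Reactants: 21 ketone; 22 methoxyallene
Product: 24 2-(1-methoxyallenyl)bicyclo[2.2.2]oct-5-en-2-ol, via 1-lithio-1-methoxyallene 23 (not isolated)
Conditions: 22, n-BuLi, THF, −40 °C; then 21, −78 °C; aq. NaHCO3
Reagents that add atoms: none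
Why: 1,2-addition of lithiated methoxyallene to the ketone; the C8 methyl points at the carbonyl bridge and blocks that face, so the nucleophile should enter from the side of the C5=C6 bridge and set C2 with the allenyl group syn to the alkene.

Step 11
Reactants: 24 allenyl carbinol
Product: 27 cis-decalin triisopropylsilyl dienol ether, via potassium alkoxide 25 (not isolated), via potassium enolate 26 (not isolated)
Conditions: KHMDS, 18-crown-6, THF, 0 °C → rt; then TIPSOTf, −78 °C; Et3N, aq. NaHCO3
Reagents that add atoms: triisopropylsilyl trifluoromethanesulfonate, CC(C)[Si](C(C)C)(C(C)C)OS(=O)(=O)C(F)(F)F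
Why: KHMDS/18-crown-6 gives the free potassium alkoxide 25, and the 1,5-diene C4=C3–C2–C7–C6=C5 undergoes a charge-accelerated [3,3] sigmatropic shift (anionic oxy-Cope rearrangement) through the boat geometry fixed by the bicycle, forming C4–C5 and cleaving C2–C7. The closest known reaction type is the anionic oxy-Cope rearrangement of 2-alkenylbicyclo[2.2.2]oct-5-en-2-ols to cis-decalins, here with an allenyl terminus. Ring A (C1–C5, C10) closes as a six-membered ring by this sigmatropic C–C bond formation between the central allene carbon and C5, not by a polar cyclization, while the old carbocycle C5–C10 becomes ring B with a C6=C7 enol ether. The new stereocentre C5 is substrate-controlled: C4 is delivered suprafacially from the C1–C2 bridge already bonded to C10, so C4 and C1 end on the same face, the C5/C10 fusion is cis and C19 is trans to C20. The step needs the allenyl group syn to the alkene (set in step 10) and the [3,3] shift to outrun 5-endo attack of the alkoxide on the allene, which strain release in the bicycle and the crown-ether-separated alkoxide should secure. The enolate 26 is silylated on oxygen by the hard silyl triflate; the triisopropylsilyl group is chosen so that ring A survives step 12, and C18 is left as the exocyclic methylene.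

Step 12
Reactants: 27 cis-decalin dienol ether
Product: 28 C7 ketone
Conditions: 10% aq. oxalic acid on SiO2, CH2Cl2, 0 °C
Reagents that add atoms: water, O
Why: chemoselective enol ether hydrolysis; the isolated C6=C7 methyl enol ether should be protonated at C6 much faster than the ring-A diene, whose C2=C3 bond carries an oxygen on each carbon and a bulky silyl group, and no stereocentre is formed (the C8 methyl is already equatorial).

Step 13
Reactants: 28 C7 ketone
Product: 29 C7 equatorial alcohol
Conditions: SmI2 (2.5 equiv), H2O, Et3N, THF, rt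
Reagents that add atoms: none
Why: single-electron (ketyl) reduction, which like a dissolving-metal reduction should give the more stable equatorial C7 alcohol (O cis to C19 and H10), whereas a hydride would be kept off the axial trajectory by the syn-axial C4 and C20 and give the axial epimer.

Step 14
Reactants: 29 C7 alcohol
Product: 30 C7 acetate
Conditions: Ac2O, DMAP, pyridine, CH2Cl2, rt
Reagents that add atoms: acetic anhydride, CC(=O)OC(C)=O
Why: DMAP-catalysed acylation of the equatorial secondary alcohol, with the silyl dienol ether and the silyl ether inert to the basic medium.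

Step 15
Reactants: 30 C7 acetate
Product: 33 diosphenol allylic alcohol, via silyloxy epoxide 31 (not isolated), via 2,3-dione 32 (not isolated)
Conditions: DMDO (1.05 equiv), acetone/CH2Cl2, −78 °C; then HF·pyridine, pyridine, THF, 0 °C → rt
Reagents that add atoms: dimethyldioxirane, CC1(C)OO1
Why: Rubottom-type oxidation; the dioxirane should epoxidize the most electron-rich, doubly oxygenated C2=C3 bond, fluoride removes the silyl group and the α-methoxy epoxide collapses with loss of methanol to the 2,3-dione, which can enolize only toward C1 and so gives the diosphenol, while the same fluoride treatment frees the C15 alcohol.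

Step 16
Reactants: 33 diosphenol allylic alcohol
Product: 34 (E)-enal
Conditions: activated MnO2, CH2Cl2, rt
Reagents that add atoms: none
Why: manganese dioxide oxidation, selective for the primary allylic alcohol and expected to keep the (E)-geometry.

Step 17
Reactants: 34 (E)-enal
Product: 35 CNP0192653.1
Conditions: NaClO2, NaH2PO4, 2-methylbut-2-ene (excess), t-BuOH/H2O, 0 °C
Reagents that add atoms: sodium chlorite, [Na+].[O-]Cl=O
Why: Pinnick oxidation of the enal to the enoic acid under buffered conditions, with the alkene scavenger taking up hypochlorous acid before it can reach the diosphenol.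

**Compound list**

1 | (tert-butyldimethylsilyloxy)acetaldehyde | O=CCO[Si](C)(C)C(C)(C)C | starting material
2 | isopropenylmagnesium bromide | C=C(C)[Mg]Br | starting material
3 | rac-1-[(tert-butyldimethylsilyl)oxy]-3-methylbut-3-en-2-ol | C=C(C)C(O)CO[Si](C)(C)C(C)(C)C | intermediate
4 | N,N-dimethylacetamide dimethyl acetal | COC(C)(OC)N(C)C | starting material
5 | ketene N,O-acetal (1-(dimethylamino)vinyl ether of 3) | C=C(N(C)C)OC(CO[Si](C)(C)C(C)(C)C)C(C)=C | intermediate
6 | (4E)-6-[(tert-butyldimethylsilyl)oxy]-N,N,4-trimethylhex-4-enamide | CN(C)C(=O)CC/C(C)=C/CO[Si](C)(C)C(C)(C)C | intermediate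
7 | tributyl[(methoxymethoxy)methyl]stannane | CCCC[Sn](CCCC)(CCCC)COCOC | starting material
8 | (methoxymethoxy)methyllithium | [Li]COCOC | intermediate
9 | (5E)-7-[(tert-butyldimethylsilyl)oxy]-1-(methoxymethoxy)-5-methylhept-5-en-2-one | COCOCC(=O)CC/C(C)=C/CO[Si](C)(C)C(C)(C)C | intermediate
10 | ethyltriphenylphosphonium bromide | CC[P+](c1ccccc1)(c1ccccc1)c1ccccc1.[Br-] | starting material
11 | ethylidenetriphenylphosphorane | CC=P(c1ccccc1)(c1ccccc1)c1ccccc1 | intermediate
12 | tert-butyl({(2E,6Z)-6-[(methoxymethoxy)methyl]-3-methylocta-2,6-dien-1-yl}oxy)dimethylsilane | C/C=C(\COCOC)CC/C(C)=C/CO[Si](C)(C)C(C)(C)C | intermediate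
13 | (2Z)-2-{(3E)-5-[(tert-butyldimethylsilyl)oxy]-3-methylpent-3-en-1-yl}but-2-en-1-ol | C/C=C(\CO)CC/C(C)=C/CO[Si](C)(C)C(C)(C)C | intermediate
14 | 2,6-dimethoxy-4-methylphenol | COc1cc(C)cc(OC)c1O | starting material
15 | masked o-benzoquinone: 2,6-dimethoxy-4-methylcyclohexa-2,4-dien-1-one carrying the O-allyl group of 13 on C6 (racemic at the ketal carbon) | COC1=CC(C)=CC(OC)(OC/C(CC/C(C)=C/CO[Si](C)(C)C(C)(C)C)=C\C)C1=O | intermediate
16 | racemic tricyclic adduct (enantiomer of the target series drawn): bicyclo[2.2.2]oct-5-en-2-one with C7–OMe bridgehead, C5 methyl, C1 ketal (OMe toward the alkene) tied to C9 by an O–C20H2 tetrahydrofuran ring, side chain on C9 syn to the alkene, C8 methyl syn to the ketone bridge | CO[C@@]12OC[C@]3(CC/C(C)=C/CO[Si](C)(C)C(C)(C)C)[C@H](C)[C@@](OC)(C=C(C)[C@H]13)C2=O | intermediate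
17 | racemic hydroxy ketone (enantiomer of the target series drawn): as 16 with C1 as CH2 and C9–CH2OH (C20) | O=C1C[C@@H]2[C@@](CO)(CC/C(C)=C/CO[Si](C)(C)C(C)(C)C)[C@H](C)[C@@]1(OC)C=C2C | intermediate
18 | (1S)-camphor-10-sulfonate of the C20 alcohol, single diastereomer | O=C1C[C@@H]2[C@@](COS(=O)(=O)C[C@]34CC[C@H](CC3=O)C4(C)C)(CC/C(C)=C/CO[Si](C)(C)C(C)(C)C)[C@H](C)[C@@]1(OC)C=C2C | intermediate
19 | C20 neopentyl iodide | O=C1C[C@@H]2[C@@](CI)(CC/C(C)=C/CO[Si](C)(C)C(C)(C)C)[C@H](C)[C@@]1(OC)C=C2C | intermediate
20 | C20 alkylzinc iodide | O=C1C[C@@H]2[C@@](C[Zn]I)(CC/C(C)=C/CO[Si](C)(C)C(C)(C)C)[C@H](C)[C@@]1(OC)C=C2C | intermediate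
21 | enantiopure ketone: 7-methoxy-5,8,9-trimethylbicyclo[2.2.2]oct-5-en-2-one (clerodane numbers), C8 and C20 methyls syn to the ketone bridge, side chain on C9 syn to the alkene | O=C1C[C@@H]2[C@@](C)(CC/C(C)=C/CO[Si](C)(C)C(C)(C)C)[C@H](C)[C@@]1(OC)C=C2C | intermediate
22 | methoxyallene | COC=C=C | starting material
23 | 1-lithio-1-methoxyallene | [Li]C(OC)=C=C | intermediate
24 | 2-(1-methoxyallenyl)bicyclo[2.2.2]oct-5-en-2-ol: C2 carbinol with the allenyl group syn to the C5=C6 bridge, OH syn to the C8–C9 bridge | C=C=C(OC)[C@@]1(O)C[C@@H]2[C@@](C)(CC/C(C)=C/CO[Si](C)(C)C(C)(C)C)[C@H](C)[C@@]1(OC)C=C2C | intermediate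
25 | potassium alkoxide of 24 | [K+].C=C=C(OC)[C@@]1([O-])C[C@@H]2[C@@](C)(CC/C(C)=C/CO[Si](C)(C)C(C)(C)C)[C@H](C)[C@@]1(OC)C=C2C | intermediate
26 | potassium C2 enolate of the cis-decalin | [K+].C=C1C(OC)=C([O-])C[C@@H]2[C@@](C)(CC/C(C)=C/CO[Si](C)(C)C(C)(C)C)[C@H](C)C(OC)=C[C@]12C | intermediate
27 | cis-decalin: C4=C18 methylene, C3–OMe, C2–OTIPS dienol ether, C6=C7 methyl enol ether, C15–OTBS | C=C1C(OC)=C(O[Si](C(C)C)(C(C)C)C(C)C)C[C@@H]2[C@@](C)(CC/C(C)=C/CO[Si](C)(C)C(C)(C)C)[C@H](C)C(OC)=C[C@]12C | intermediate
28 | C7 ketone with ring-A silyl dienol ether intact | C=C1C(OC)=C(O[Si](C(C)C)(C(C)C)C(C)C)C[C@@H]2[C@@](C)(CC/C(C)=C/CO[Si](C)(C)C(C)(C)C)[C@H](C)C(=O)C[C@]12C | intermediate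
29 | C7 equatorial alcohol (OH cis to C19 and H10) | C=C1C(OC)=C(O[Si](C(C)C)(C(C)C)C(C)C)C[C@@H]2[C@@](C)(CC/C(C)=C/CO[Si](C)(C)C(C)(C)C)[C@H](C)[C@@H](O)C[C@]12C | intermediate
30 | C7 acetate | C=C1C(OC)=C(O[Si](C(C)C)(C(C)C)C(C)C)C[C@@H]2[C@@](C)(CC/C(C)=C/CO[Si](C)(C)C(C)(C)C)[C@H](C)[C@@H](OC(C)=O)C[C@]12C | intermediate
31 | C2/C3 silyloxy methoxy epoxide (epoxide configuration not defined) | C=C1C2(OC)OC2(O[Si](C(C)C)(C(C)C)C(C)C)C[C@@H]3[C@@](C)(CC/C(C)=C/CO[Si](C)(C)C(C)(C)C)[C@H](C)[C@@H](OC(C)=O)C[C@]13C | intermediate
32 | 2,3-dione (C15–OTBS still in place) | C=C1C(=O)C(=O)C[C@@H]2[C@@](C)(CC/C(C)=C/CO[Si](C)(C)C(C)(C)C)[C@H](C)[C@@H](OC(C)=O)C[C@]12C | intermediate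
33 | diosphenol allylic alcohol (C2 enol, C3 ketone, C4=C18, C7–OAc, C15–OH) | C=C1C(=O)C(O)=C[C@@H]2[C@@](C)(CC/C(C)=C/CO)[C@H](C)[C@@H](OC(C)=O)C[C@]12C | intermediate
34 | (13E)-C15 enal | C=C1C(=O)C(O)=C[C@@H]2[C@@](C)(CC/C(C)=C/C=O)[C@H](C)[C@@H](OC(C)=O)C[C@]12C | intermediate
35 | CNP0192653.1: 7-acetoxy-2-hydroxy-3-oxo-cis-cleroda-1,4(18),13E-trien-15-oic acid | C=C1C(=O)C(O)=C[C@@H]2[C@@](C)(CC/C(C)=C/C(=O)O)[C@H](C)[C@@H](OC(C)=O)C[C@]12C | target

**Step count and risks**

Total steps: 17. Longest linear sequence: 17 (from 1; compounds 2, 4, 7, 10, 14 and 22 enter as purchased reagents).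

Steps most likely to fail:

1. Step 11. The alkoxide may attack the allene terminus in a 5-endo cyclization, or the bicycle may fragment, before the [3,3] shift takes place. Fallback, setting out from 24: silylation with N-(trimethylsilyl)imidazole gives the trimethylsilyl ether F1. Heating F1 in o-dichlorobenzene (about 190 °C, sealed tube) should bring about the neutral siloxy-Cope rearrangement, with no alkoxide present, to the trimethylsilyl dienol ether F2. Methyllithium followed by triisopropylsilyl triflate exchanges the silyl group, and the route is rejoined at 27.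

2. Step 12. The acid may also cleave the ring-A silyl dienol ether, or move the exocyclic double bond into the ring, while the C6=C7 enol ether is hydrolysed. Fallback, setting out from 27: both enol ethers are hydrolysed on purpose (1 M HCl, THF, 0 °C) to the 2,7-diketone F3, which has a 3-methoxy-4-methylene-2-ketone in ring A. Ring A alone is then silylated again by soft enolization (TIPSOTf, Et3N, CH2Cl2, −78 °C), because C3–H is allylic and α to the ketone whereas the C7 ketone has only hindered α-positions. This returns to 28.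

3. Step 8. The two diastereomeric sulfonates may not separate, so that no resolution is achieved. Fallback, setting out from 17: mesylation (MsCl, Et3N) gives the racemic mesylate F4, and NaI/Zn reduction gives the racemic ketone F5. Addition of lithiated (S)-N,S-dimethyl-S-phenylsulfoximine gives two β-hydroxy sulfoximines, which are separated. Thermolysis of the adduct of the target series F6 (toluene, 110 °C) releases the enantiopure ketone and rejoins the route at 21.

Further compounds
F1 | step 11 | trimethylsilyl ether of carbinol 24 | C=C=C(OC)[C@@]1(O[Si](C)(C)C)C[C@@H]2[C@@](C)(CC/C(C)=C/CO[Si](C)(C)C(C)(C)C)[C@H](C)[C@@]1(OC)C=C2C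
F2 | step 11 | cis-decalin trimethylsilyl dienol ether (trimethylsilyl analogue of 27) | C=C1C(OC)=C(O[Si](C)(C)C)C[C@@H]2[C@@](C)(CC/C(C)=C/CO[Si](C)(C)C(C)(C)C)[C@H](C)C(OC)=C[C@]12C
F3 | step 12 | 2,7-diketone with 3-methoxy-4-methylene ring A (C3 configuration not defined) | C=C1C(OC)C(=O)C[C@@H]2[C@@](C)(CC/C(C)=C/CO[Si](C)(C)C(C)(C)C)[C@H](C)C(=O)C[C@]12C
F4 | step 8 | racemic C20 mesylate of 17 (one enantiomer drawn) | O=C1C[C@@H]2[C@@](COS(C)(=O)=O)(CC/C(C)=C/CO[Si](C)(C)C(C)(C)C)[C@H](C)[C@@]1(OC)C=C2C
F5 | step 8 | racemic ketone (racemate of 21, one enantiomer drawn) | O=C1C[C@@H]2[C@@](C)(CC/C(C)=C/CO[Si](C)(C)C(C)(C)C)[C@H](C)[C@@]1(OC)C=C2C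
F6 | step 8 | β-hydroxy sulfoximine from the target-series ketone and (S)-N,S-dimethyl-S-phenylsulfoximine | CN=[S@@](=O)(c1ccccc1)C[C@@]1(O)C[C@@H]2[C@@](C)(CC/C(C)=C/CO[Si](C)(C)C(C)(C)C)[C@H](C)[C@@]1(OC)C=C2C
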